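## Structural features

- The target 15 is an unsymmetrical benzil. One carbonyl of the 1,2-dione carries a 4-methoxyphenyl ring (ring C); the other is bonded to C6 of a 2,2-dimethyl-2H-chromene.
- The chromene is a benzene ring A fused through C4a–C8a to a pyran ring B (O1, C2 with two methyl groups, C3=C4).
- Ring A carries five substituents in unbroken sequence: C4a (ring fusion), C5 (methoxy), C6 (dione), C7 (hydroxy) and C8a (O1). Only C8 keeps a hydrogen.
- There is no stereocentre, and the only C=C bond outside the arenes lies in a ring, so no configuration has to be controlled.
- Several groups are fragile: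
  - the 1,2-dione, which alkoxide or hydroxide would push into benzilic rearrangement or cleavage;
  - the electron-rich C3=C4 bond, which is sensitive to strong acid, electrophiles and hydrogenation;
  - the 5-methoxy group ortho to a carbonyl, which boron and aluminium halides cleave;
  - the 7-hydroxy group, which can add to the distal carbonyl.
- The real difficulty is the O5/C6-acyl/O7 array. The two oxygens flank the same carbonyl, yet one is methylated and the other free, and ring B must be placed correctly relative to them.
- The key step uses the fact that O5 and O7 are both ortho to the C6 carbonyl, so each can enter as an alkoxide displacing fluoride from a carbon that this carbonyl activates. The two sites differ only in their other neighbour: C4a (with the peri C4–H) for C5, and C8–H for C7.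

## Logic of the disconnections

**15 to 14.** The O7–H bond is traced back to an O7–CH2 bond to a 4-methoxybenzyl group. O7 has to enter as an alkoxide, and a free phenoxide formed at that stage would deactivate the ring for the second substitution, so it must carry a carbon group that comes off under neutral conditions. The gain is that both oxygens flanking C6 in 14 are ethers and can both derive from alkoxides. The demand is an oxidant that takes hydride only from the benzylic CH2; ring B has no hydrogen at C2 and the dione has no C–H beside it.

**14 to 13.** The anisyl-side C=O is redrawn as a dimethyl ketal (two C–O bonds). A free 1,2-dione cannot meet alkoxides, whereas in 13 that carbon is no longer electrophilic and the C6 ketone is not enolisable. The demand is a hydrolysis mild enough for C3=C4 and for the benzyl ether. It is placed before the benzyl ether is removed, so that O7 is not free when the oxocarbenium ion forms.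

**13 to 10 and 11.** The aryl C7–O and C5–O bonds are cut, with methoxide as the second oxygen source. Both carbons are ortho to the C6 carbonyl, so both oxygens can be delivered by addition–elimination on a difluoride. This reduces the penta-substituted ring A to 10, whose substituent pattern descends from a symmetric phenol. The demand is order: the first alkoxide must take C7 and stop at 12, and the second must then take C5.

**10 to 5 and 8.** The C6–C(=O) bond is cut. C6–H of 5 lies between two fluorines and is the most acidic position of the arene, and 8 carries both dione carbons, one already as the ketal. The molecule falls into two halves of similar size. The demand is that the aryllithium 9 is kept cold (it can lose lithium fluoride) and adds only once, which the N-methoxy-N-methylamide provides.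

**8 to 7 to 6.** The amide C–N bond and the two ketal C–O bonds are cut, leading to the commercial keto ester 6. The demands are ketalisation of the ketone without touching the ester, and aminolysis of an ester next to a fully substituted carbon.

**5 to 3 to 1 and 2.** In ring B the C4–C4a and O1–C2 bonds are cut, leading through 4 to the aryl propargyl ether 3. The tertiary C–O bond of 3 is then cut to give 1 and 2. The two ortho positions of 1 are equivalent, so the sigmatropic shift has no regiochemical choice, and ring B with all its carbons arrives in two steps. The demands are a tertiary propargylic etherification and a thermal cascade on a fluorine-deactivated ring.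

## Other disconnections considered

**Alternative 1:** Benzannulation that builds ring A.

- **Cut:** C4a–C8a and C5–C6 (and, in the ring-closing event, C8–C8a). Ring A is assembled from the cyclobutenone 3-isopropoxy-2-[(4-methoxyphenyl)ethynyl]cyclobut-2-en-1-one A1 and the ynol ether 1-methoxy-5-methylhex-4-en-1-yne A2.
- **Forward key step (Danheiser benzannulation):** Heating A1 with A2 would open the four-membered ring to a vinylketene. This adds A2 in a [2+2] sense, ketene carbon to the prenyl-bearing alkyne carbon and C2 of A1 to the methoxy-bearing carbon. A 4π opening, a 6π closure and tautomerisation would then give the phenol A3, in which ring A has five substituents and keeps C8–H.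
- **In its favour:** Every position on ring A is dictated by the connectivity of the pericyclic cascade. O5 (methyl, from A2) and O7 (isopropyl, from A1) are told apart with no selectivity question, which is better than the chosen plan on that point. The convergence is equal.
- **Against it here:**
  - Neither A1 nor A2 is commercial, and each needs several steps.
  - After A3, ring B must still be closed by oxidative cyclisation of the prenyl group onto O1.
  - The diarylalkyne must be oxidised to the dione beside the electron-rich C3=C4 bond.
  - The isopropyl ether must be cleaved by a boron or aluminium halide without loss of the 5-methoxy group, which is ortho to the same carbonyl.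
  - O7 cannot be freed earlier, because a phenol ortho to the alkyne tends to close onto it.
- **Comparison:** On structure it is the more rigorous plan for ring A. On mechanism it trades one steric question for several late chemoselectivity questions. On step economy it is clearly longer than the eight steps of the chosen plan, counting the syntheses of A1 and A2 and at least three steps after A3.

**Alternative 2:** Iodine-blocked propargyl ether Claisen cascade.

- **Cut:** The same pair of bonds as step 2 of the chosen plan (C4–C4a and O1–C2 of ring B), but on a ring A that already carries O5, O7, a C6 formyl group and an iodine at C8. The substrate is 2-hydroxy-3-iodo-6-methoxy-4-[(2-methylbut-3-yn-2-yl)oxy]benzaldehyde A4.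
- **Forward key step:** Heating A4 would trigger a [3,3] shift to the only free ortho carbon (the future C4a), which breaks the O1–C bond. Enolisation, a 1,5-hydrogen shift to an ortho-quinone methide and an oxa-6π closure then make the O1–C2 bond again. The product would be 7-hydroxy-8-iodo-5-methoxy-2,2-dimethyl-2H-chromene-6-carbaldehyde A5.
- **In its favour:** The O5/O7 distinction is in place from the start, O5 as a methyl ether and O7 as a carbonyl-chelated phenol. This is better than the chosen plan, where it rests on a steric preference. The cascade is the equal of step 2 in reliability.
- **Against it here:**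
  - Without the halogen the shift could also go to C8, so iodine costs one step to install and one to remove, and its reductive removal must spare C3=C4 and the aldehyde.
  - An electron-rich aryl iodide is a doubtful passenger at the temperature of the rearrangement.
  - After A5 the whole anisoyl carbonyl unit still has to be attached to the aldehyde (acyl-anion addition, oxidation, O7 protection and release), so the dione is built last, on the most functionalised intermediate.
- **Comparison:** On structure it settles the oxygen pattern early but pays with a blocking group. On mechanism the two plans are close, since both use the same cascade. On step economy it is longer in the linear sequence, whereas the chosen plan needs no blocking group because its phenol is symmetric.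

**Alternative 3:** Oxidative aryl shift to an isoflavone, then excision of one carbon.

- **Cut:** The bond between ring C and the carbon that becomes the anisyl-side carbonyl, together with a temporary O7–C bond. The dione is traced to an isoflavone with one extra carbon, and that to the chalcone (E)-1-(7-hydroxy-5-methoxy-2,2-dimethyl-3,4-dihydro-2H-chromen-6-yl)-3-(4-methoxyphenyl)prop-2-en-1-one A6.
- **Forward key step:** Tl(NO3)3 in methanol would add to the enone C=C of A6. The 4-methoxyphenyl group would migrate from the β to the α carbon as monovalent thallium departs, giving a β-keto dimethyl acetal. Acid would close this through O7 to 5-methoxy-3-(4-methoxyphenyl)-8,8-dimethyl-7,8-dihydro-4H,6H-pyrano[3,2-g]chromen-4-one A7. Oxidative cleavage of the pyranone C2=C3 bond (loss of the resulting O7 formate) and dehydrogenation of ring B would follow.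
- **In its favour:** O7 needs no protecting group; it is tied up in the pyranone and emerges free, which is better than the chosen plan on that point. A6 comes from a simple aldol condensation. The direction of the aryl shift is as unambiguous as lithiation between two fluorines, so the two are equal there.
- **Against it here:**
  - Trivalent thallium is used stoichiometrically and is highly toxic.
  - Ring B has to stay saturated in A6 and A7, because both the thallium reagent and the cleavage oxidant would attack C3=C4. A late dehydrogenation on the free phenol dione is therefore required.
  - Ring A of A6 already needs the O5/O7 distinction and a regiocontrolled ring B annulation, so the hard problem is moved, not solved.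
  - One carbon is installed only to be removed.
- **Comparison:** On structure it leaves ring A unsolved. On mechanism its key step is well precedented, but its endgame is oxidative and harsh. On step economy it is no shorter than the chosen plan and less atom-economical.

Key step: step 6

**Remarks on the chemistry**

- 15 has no stereocentre, so no step has to set or preserve configuration.
- Ketone 10 itself has no symmetry. The regiochemical questions of ring B formation and C6 metalation are removed by the mirror symmetry of 1 and 3 and by the unique position of C6–H between two fluorines in 5.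
- Fluorine is kept as the leaving group at both carbons, and the acyclic dimethyl ketal as the mask, because fluoride is the fastest leaving group in addition–elimination and this ketal is the easiest to hydrolyse.
- The design is refined in two places: 10 is made through amide 8, and the product is unmasked ketal first, benzyl ether second.

## Steps

**Step 1**
Reactants: 1 3,5-difluorophenol; 2 3-chloro-3-methylbut-1-yne
Product: 3 1,3-difluoro-5-[(2-methylbut-3-yn-2-yl)oxy]benzene
Conditions: K2CO3, KI (cat.), CuI (cat.), acetone, 56 °C
Reagents that add atoms: none
Why: Copper-assisted propargylic etherification: the copper acetylide of 2 ionises at the tertiary carbon and the phenoxide of the acidic phenol 1 captures it there, which avoids a direct SN2 at a tertiary centre.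

**Step 2**
Reactants: 3 1,3-difluoro-5-[(2-methylbut-3-yn-2-yl)oxy]benzene
Product: 5 5,7-difluoro-2,2-dimethyl-2H-chromene, via allenylphenol 4 (not isolated)
Conditions: PhNEt2, 190 °C
Reagents that add atoms: none
Why: Aromatic propargyl Claisen rearrangement to either of the two equivalent ortho carbons, enolisation to 4, 1,5-hydrogen shift to the ortho-quinone methide and oxa-6π electrocyclisation should close ring B. The symmetry of 3 allows only one chromene; the fluorines slow the [3,3] shift, hence the high temperature.

**Step 3**
Reactants: 6 methyl 2-(4-methoxyphenyl)-2-oxoacetate
Product: 7 methyl 2,2-dimethoxy-2-(4-methoxyphenyl)acetate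
Conditions: HC(OMe)3, MeOH, H2SO4 (cat.), 65 °C
Reagents that add atoms: trimethyl orthoformate (COC(OC)OC); methanol (CO)
Why: Acid-catalysed ketalisation of the ester-activated ketone, driven by the orthoformate, which removes water as methyl formate. The methyl ester is unchanged in methanol.

**Step 4**
Reactants: 7 methyl 2,2-dimethoxy-2-(4-methoxyphenyl)acetate
Product: 8 N,2,2-trimethoxy-2-(4-methoxyphenyl)-N-methylacetamide
Conditions: MeNH(OMe)·HCl, iPrMgCl, THF, −20 → 0 °C
Reagents that add atoms: N,O-dimethylhydroxylamine hydrochloride (CNOC.Cl)
Why: Ester aminolysis by the chloromagnesium amide (Weinreb amide synthesis); the two α-alkoxy groups activate the ester and the basic medium leaves the ketal intact. The amide is preferred to the ester as acyl donor because its adduct with 9 stays chelated until quench and releases no methoxide beside the fluoride-bearing ketone.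

**Step 5**
Reactants: 5 5,7-difluoro-2,2-dimethyl-2H-chromene; 8 N,2,2-trimethoxy-2-(4-methoxyphenyl)-N-methylacetamide
Product: 10 1-(5,7-difluoro-2,2-dimethyl-2H-chromen-6-yl)-2,2-dimethoxy-2-(4-methoxyphenyl)ethan-1-one, via aryllithium 9 (not isolated)
Conditions: LiN(iPr)2, THF, −78 °C; then 8, −78 → −50 °C; aq. NH4Cl
Reagents that add atoms: none
Why: Directed ortho-metalation at the C–H flanked by two fluorines (the most acidic site; a non-nucleophilic amide base spares C3=C4), followed by Weinreb ketone synthesis through a chelated tetrahedral adduct that collapses only on quench. The low temperature keeps 9 from losing lithium fluoride.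

**Step 6**
Reactants: 10 1-(5,7-difluoro-2,2-dimethyl-2H-chromen-6-yl)-2,2-dimethoxy-2-(4-methoxyphenyl)ethan-1-one; 11 (4-methoxyphenyl)methanol
Product: 13 2,2-dimethoxy-1-{5-methoxy-7-[(4-methoxybenzyl)oxy]-2,2-dimethyl-2H-chromen-6-yl}-2-(4-methoxyphenyl)ethan-1-one, via monofluoro benzyl ether 12 (not isolated)
Conditions: 11, KN(SiMe3)2 (1.0 equiv), THF, −40 °C, added to 10, −40 → 0 °C; then NaOMe, DMF, 0 → 50 °C
Reagents that add atoms: sodium methoxide (C[O-].[Na+])
Why: Each displacement is an addition–elimination (SNAr): the alkoxide adds to the fluorine-bearing carbon, the charge of the cyclohexadienyl (Meisenheimer) anion is taken up by C6 and its carbonyl as an enolate, and fluoride leaves. The closest known reaction type is the stepwise alkoxide substitution of 2,6-difluoroaryl ketones and nitriles, where fluoride is displaced far faster than any alkoxy group. No ring is closed and no stereocentre is formed. Two selectivities are needed: C7 before C5, and one substitution before two. For the first, C7 has only C8–H as its other neighbour while C5 is buttressed by the ring-fusion carbon C4a and the peri C4–H, so the larger benzylic alkoxide, used as the limiting reagent and added cold to 10, should choose C7 and give 12. For the second, the new C7 alkoxy group donates into the C6 carbonyl and weakens its pull, so the C5 fluorine should survive the cold stage and yield only on warming to the small methoxide in excess. The ketone is not enolisable and the second carbonyl is a ketal, so reversible addition to the hindered C6 carbonyl is the only side equilibrium expected. The two sites are electronically alike (both ortho to the carbonyl and meta to O1), so the site preference rests on sterics and should be regarded as moderate, not assured.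

**Step 7**
Reactants: 13 2,2-dimethoxy-1-{5-methoxy-7-[(4-methoxybenzyl)oxy]-2,2-dimethyl-2H-chromen-6-yl}-2-(4-methoxyphenyl)ethan-1-one
Product: 14 1-{5-methoxy-7-[(4-methoxybenzyl)oxy]-2,2-dimethyl-2H-chromen-6-yl}-2-(4-methoxyphenyl)ethane-1,2-dione
Conditions: TsOH·H2O (cat.), acetone–H2O, 40 °C
Reagents that add atoms: water (O)
Why: Acid-catalysed ketal hydrolysis through an oxocarbenium ion stabilised by the 4-methoxyphenyl group. It is run while O7 is still benzylated so that no ortho phenol can trap the cation as a cyclic mixed ketal; the aryl benzyl ether and C3=C4 should tolerate dilute sulfonic acid in wet acetone.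

**Step 8**
Reactants: 14 1-{5-methoxy-7-[(4-methoxybenzyl)oxy]-2,2-dimethyl-2H-chromen-6-yl}-2-(4-methoxyphenyl)ethane-1,2-dione
Product: 15 1-(7-hydroxy-5-methoxy-2,2-dimethyl-2H-chromen-6-yl)-2-(4-methoxyphenyl)ethane-1,2-dione
Conditions: DDQ, CH2Cl2–pH 7 buffer, 0 → 25 °C
Reagents that add atoms: none
Why: Oxidative cleavage of the 4-methoxybenzyl ether: hydride abstraction from the benzylic CH2, addition of water and collapse of the hemiacetal to the phenol and 4-methoxybenzaldehyde. Ring B offers no abstractable hydrogen (C2 is quaternary), the dione is inert, and the liberated phenol is hydrogen-bonded to the C6 carbonyl, which protects it from further oxidation.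

## Compound list

1 | 3,5-difluorophenol | Oc1cc(F)cc(F)c1 | starting material
2 | 3-chloro-3-methylbut-1-yne | CC(C)(Cl)C#C | starting material
3 | 1,3-difluoro-5-[(2-methylbut-3-yn-2-yl)oxy]benzene | C#CC(C)(C)Oc1cc(F)cc(F)c1 | intermediate
4 | 3,5-difluoro-2-(3-methylbuta-1,2-dien-1-yl)phenol | CC(C)=C=Cc1c(O)cc(F)cc1F | intermediate (not isolated)
5 | 5,7-difluoro-2,2-dimethyl-2H-chromene | CC1(C)C=Cc2c(F)cc(F)cc2O1 | intermediate
6 | methyl 2-(4-methoxyphenyl)-2-oxoacetate | COC(=O)C(=O)c1ccc(OC)cc1 | starting material
7 | methyl 2,2-dimethoxy-2-(4-methoxyphenyl)acetate | COC(=O)C(OC)(OC)c1ccc(OC)cc1 | intermediate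
8 | N,2,2-trimethoxy-2-(4-methoxyphenyl)-N-methylacetamide | CON(C)C(=O)C(OC)(OC)c1ccc(OC)cc1 | intermediate
9 | (5,7-difluoro-2,2-dimethyl-2H-chromen-6-yl)lithium | [Li]c1c(F)cc2OC(C)(C)C=Cc2c1F | intermediate (not isolated)
10 | 1-(5,7-difluoro-2,2-dimethyl-2H-chromen-6-yl)-2,2-dimethoxy-2-(4-methoxyphenyl)ethan-1-one | COc1ccc(C(OC)(OC)C(=O)c2c(F)cc3OC(C)(C)C=Cc3c2F)cc1 | intermediate
11 | (4-methoxyphenyl)methanol | COc1ccc(CO)cc1 | starting material
12 | 1-{5-fluoro-7-[(4-methoxybenzyl)oxy]-2,2-dimethyl-2H-chromen-6-yl}-2,2-dimethoxy-2-(4-methoxyphenyl)ethan-1-one | COc1ccc(COc2cc3OC(C)(C)C=Cc3c(F)c2C(=O)C(OC)(OC)c2ccc(OC)cc2)cc1 | intermediate (not isolated)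
13 | 2,2-dimethoxy-1-{5-methoxy-7-[(4-methoxybenzyl)oxy]-2,2-dimethyl-2H-chromen-6-yl}-2-(4-methoxyphenyl)ethan-1-one | COc1ccc(COc2cc3OC(C)(C)C=Cc3c(OC)c2C(=O)C(OC)(OC)c2ccc(OC)cc2)cc1 | intermediate
14 | 1-{5-methoxy-7-[(4-methoxybenzyl)oxy]-2,2-dimethyl-2H-chromen-6-yl}-2-(4-methoxyphenyl)ethane-1,2-dione | COc1ccc(COc2cc3OC(C)(C)C=Cc3c(OC)c2C(=O)C(=O)c2ccc(OC)cc2)cc1 | intermediate
15 | 1-(7-hydroxy-5-methoxy-2,2-dimethyl-2H-chromen-6-yl)-2-(4-methoxyphenyl)ethane-1,2-dione | COc1ccc(C(=O)C(=O)c2c(O)cc3c(c2OC)C=CC(C)(C)O3)cc1 | target

## Step count and least certain steps

Total step count: 8. Longest linear sequence: 6 (steps 1, 2, 5, 6, 7, 8); steps 3 and 4 form the two-step side branch that delivers 8.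

**Step 6 (key step).**
- Most likely failure: loss of site control in the first fluoride displacement, with attack at the hindered C5 competing with attack at C7 because the two carbons differ only sterically. A second benzylic alkoxide may also add before methoxide is introduced.
- Fallback: set out from 10 and run the two substitutions as separate, purified stages with a much bulkier first nucleophile. KOC(CH3)3 in THF at 0 °C should give 1-(7-tert-butoxy-5-fluoro-2,2-dimethyl-2H-chromen-6-yl)-2,2-dimethoxy-2-(4-methoxyphenyl)ethan-1-one F1. NaOMe in DMF at 50 °C should then give 1-(7-tert-butoxy-5-methoxy-2,2-dimethyl-2H-chromen-6-yl)-2,2-dimethoxy-2-(4-methoxyphenyl)ethan-1-one F2. Cold aqueous CF3CO2H in CH2Cl2 should remove the tert-butyl group and the ketal together, and the sequence comes back to the route at 15, bypassing 13 and 14.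

**Step 5.**
- Most likely failure: slow acyl transfer from an amide whose carbonyl sits beside a fully substituted carbon to the fluorine-stabilised aryllithium. Warming would then be needed, and elimination of lithium fluoride to an aryne would set in.
- Fallback: set out from 7 and reduce it with iBu2AlH at −78 °C to 2,2-dimethoxy-2-(4-methoxyphenyl)acetaldehyde F3. Add F3 to 9 at −78 °C, where an aldehyde should react quickly, to give racemic 1-(5,7-difluoro-2,2-dimethyl-2H-chromen-6-yl)-2,2-dimethoxy-2-(4-methoxyphenyl)ethan-1-ol F4. Oxidise F4 with Dess–Martin periodinane, which removes the temporary stereocentre and comes back to the route at 10.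

**Step 7.**
- Most likely failure: acid-promoted damage during ketal cleavage, either protonation of the electron-rich C3=C4 bond or premature ionisation of the benzylic ether with benzylation of C8. The hydrolysis may also stall, because the neighbouring carbonyl destabilises the oxocarbenium ion.
- Fallback: set out from 13 and reverse the order of unmasking. DDQ in CH2Cl2–buffer should give 1-(7-hydroxy-5-methoxy-2,2-dimethyl-2H-chromen-6-yl)-2,2-dimethoxy-2-(4-methoxyphenyl)ethan-1-one F5, which no longer holds an acid-labile benzyl group. Its ketal can then be hydrolysed in aqueous acetic acid–THF; any cyclic mixed ketal formed by O7 is in equilibrium in water and should drain to the open dione. The sequence comes back to the route at 15, bypassing 14.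

**Step 4.**
- Most likely failure: incomplete aminolysis of the hindered ester; forcing it invites attack of the Grignard reagent itself on the carbonyl.
- Fallback: set out from 7 and saponify it with LiOH in THF–water to 2,2-dimethoxy-2-(4-methoxyphenyl)acetic acid F6, liberated cold and used at once. Activate F6 with 1,1'-carbonyldiimidazole and treat it with N,O-dimethylhydroxylamine hydrochloride, which comes back to the route at 8.

## Further compounds

F1 | step 6 | 1-(7-tert-butoxy-5-fluoro-2,2-dimethyl-2H-chromen-6-yl)-2,2-dimethoxy-2-(4-methoxyphenyl)ethan-1-one | COc1ccc(C(OC)(OC)C(=O)c2c(OC(C)(C)C)cc3OC(C)(C)C=Cc3c2F)cc1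
F2 | step 6 | 1-(7-tert-butoxy-5-methoxy-2,2-dimethyl-2H-chromen-6-yl)-2,2-dimethoxy-2-(4-methoxyphenyl)ethan-1-one | COc1ccc(C(OC)(OC)C(=O)c2c(OC(C)(C)C)cc3OC(C)(C)C=Cc3c2OC)cc1
F3 | step 5 | 2,2-dimethoxy-2-(4-methoxyphenyl)acetaldehyde | COc1ccc(C(OC)(OC)C=O)cc1
F4 | step 5 | 1-(5,7-difluoro-2,2-dimethyl-2H-chromen-6-yl)-2,2-dimethoxy-2-(4-methoxyphenyl)ethan-1-ol (racemic) | COc1ccc(C(OC)(OC)C(O)c2c(F)cc3OC(C)(C)C=Cc3c2F)cc1
F5 | step 7 | 1-(7-hydroxy-5-methoxy-2,2-dimethyl-2H-chromen-6-yl)-2,2-dimethoxy-2-(4-methoxyphenyl)ethan-1-one | COc1ccc(C(OC)(OC)C(=O)c2c(O)cc3OC(C)(C)C=Cc3c2OC)cc1
F6 | step 4 | 2,2-dimethoxy-2-(4-methoxyphenyl)acetic acid | COc1ccc(C(OC)(OC)C(O)=O)cc1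
A1 | alternative 1 | 3-isopropoxy-2-[(4-methoxyphenyl)ethynyl]cyclobut-2-en-1-one | COc1ccc(C#CC2=C(OC(C)C)CC2=O)cc1
A2 | alternative 1 | 1-methoxy-5-methylhex-4-en-1-yne | COC#CCC=C(C)C
A3 | alternative 1 | 3-methoxy-4-[(4-methoxyphenyl)ethynyl]-2-(3-methylbut-2-en-1-yl)-5-(propan-2-yloxy)phenol | COc1ccc(C#Cc2c(OC(C)C)cc(O)c(CC=C(C)C)c2OC)cc1
A4 | alternative 2 | 2-hydroxy-3-iodo-6-methoxy-4-[(2-methylbut-3-yn-2-yl)oxy]benzaldehyde | COc1cc(OC(C)(C)C#C)c(I)c(O)c1C=O
A5 | alternative 2 | 7-hydroxy-8-iodo-5-methoxy-2,2-dimethyl-2H-chromene-6-carbaldehyde | COc1c(C=O)c(O)c(I)c2OC(C)(C)C=Cc12
A6 | alternative 3 | (E)-1-(7-hydroxy-5-methoxy-2,2-dimethyl-3,4-dihydro-2H-chromen-6-yl)-3-(4-methoxyphenyl)prop-2-en-1-one | COc1ccc(/C=C/C(=O)c2c(O)cc3OC(C)(C)CCc3c2OC)cc1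
A7 | alternative 3 | 5-methoxy-3-(4-methoxyphenyl)-8,8-dimethyl-7,8-dihydro-4H,6H-pyrano[3,2-g]chromen-4-one | COc1ccc(-c2coc3cc4OC(C)(C)CCc4c(OC)c3c2=O)cc1
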